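## The problem

Compound 35 is a decalin diterpenoid acid. Ring A (C1–C5, C10) and ring B (C5–C10) share the C5–C10 bond, and C10 is olefinic (C1=C10), so only C5 of the fusion is stereogenic. C17 and C20 are the methyl groups on C8 and C9, C18 and C19 are the carbons on C4, and C11–C16 is the side chain. Four stereocentres must be set, (4S,5S,8R,9S). C8 and C9 are adjacent in ring B and carry cis methyl groups; that face is called β below. C9 is quaternary with the chain on the α face, H-5 is α, and C4 is a second quaternary centre with methyl β and carboxyl α. C8, C9 and C5 lie in one six-membered ring and can be tied together by one concerted event. C4 is insulated from them and can be controlled only from C5, by telling apart two groups on C4 that differ in their relation to the C5–C6 bond. The C1=C10 alkene is trisubstituted, exocyclic to ring B and flanked by the quaternary C9; it must be placed regioselectively and will drift to C5=C10 under acid. The chain ends in a primary allylic propanoate on an (E)-trisubstituted alkene, which tolerates neither hydroxide, thiolate, hydride nor zerovalent palladium, so the hindered C19 acid must be free before that ester is made. The key step is possible because ring B holds the C8 methine and the quaternary C9 next to the fusion bond. Cutting C8–C9 and C5–C10 turns ring B into a C5=C6–C7=C8 diene and a C9=C10 dienophile. A carbonyl at C1 activates that dienophile and ties it to C5 through C1–C4, so one cycloaddition closes both rings and leaves at C1 the oxygen from which the alkene is later made.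

## Retrosynthesis

**35 to 33 and 31.** The propanoate C–O bond is cut first, since the ester would survive none of the earlier operations. Hydroxy acid 33 is acylated at the primary allylic hydroxyl only; the neopentyl-type carboxyl can at most form a mixed anhydride that water reopens. 33 comes from methyl ester silyl ether 31 by O–CH3 cleavage and desilylation. This asks for an ester cleavage that does not need attack at the shielded acyl carbon.

**31 to 25 and 29.** The C12–C13 bond is cut between an sp3 and an sp2 carbon. An olefination across C13=C14 would start from a methyl ketone and give E/Z mixtures. The coupling instead takes the alkene geometry intact from vinyl iodide 29. Primary iodide 25 carries only an ester and a trisubstituted alkene, both tolerated by an alkylzinc. The forward Negishi coupling must proceed without β-hydride elimination and with retention at C13.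

**29 to 27 and 26.** The C–I and C–H bonds across the alkene are cut. Syn hydrozirconation of silyl ether 27, made from but-2-yn-1-ol 26, puts the metal trans to the CH2O group. The forward step must place zirconium on the methyl-bearing carbon.

**25 to 23, 22, 20, 19 and 18.** Iodide 25 comes from silyl ether 23 by deprotection and iodination. In 23 the 4β-methyl is traced to a 4β-hydroxymethyl group (xanthate 22, hydroxy acid 20) and that to an ester, which leads to the geminal diester 18. The two esters of 18 are diastereotopic. The α-ester is trans to C6 on the neighbouring C5 and pseudo-equatorial, so half-saponification should select it and give acid 19. The carboxylate then shields C19 while C18 is reduced. This costs five steps for one methyl group. The cost is accepted because the diester keeps the cyclisation precursor free of stereocentres. The forward steps ask for one selective hydrolysis and a deoxygenation at a neopentyl carbon.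

**18 to 16 and 15.** The C1=C10 alkene is traced to the axial 1α-alcohol 16 and to ketone 15. An enol triflate at C1=C10 was considered and set aside. It would hold its oxygen in the alkene plane against the equatorial substituent of the quaternary C9 (A(1,3) strain), so enolisation is expected to turn toward C2. Dehydration of the alcohol leaves only hydrogen on C1. The elimination needs the C1 oxygen axial and anti to H-10, which a trans-fused decalin provides.

**15 to 13.** The C6–C7 single bond is traced to the alkene of cycloadduct 13, and the trans fusion to the cis fusion by epimerisation at C10 next to the ketone. Nothing of value is lost, because C10 ends olefinic.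

**13 to 12.** C8–C9 and C5–C10 are cut together. Cutting ring A alone would leave the contiguous C8/C9 pair unsolved. This cut removes both rings and four stereocentres and leaves the open-chain trienone 12, whose only stereochemical content is three alkene geometries. The forward reaction must run endo with respect to the tether carbonyl and on one face of the enone.

**12 to 10 and 7.** The C2–C3 bond is cut as a Michael addition of the extended enolate of alkylidenemalonate 10 to the vinyl terminus of divinyl ketone 7. The alternative of building the enone after alkylation needs an organometallic in the presence of the malonate. The forward reaction must take place at the α-carbon of the ambident anion, which also moves the unsaturation into the (1E,3E)-diene.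

**10 and 7 to starting materials.** 10 is the Knoevenagel product of dimethyl malonate 8 and (E)-pent-2-enal 9. 7 comes from dienol 6 by oxidation. 6 comes from silyl ether 2 of but-3-yn-1-ol 1 by methyl-metalation of the alkyne and addition to acrolein 3. The carbometalation fixes the (E)-geometry of the dienophile.

## Roads not taken

**Alternative 1:** Ring A is cut at C4–C5 and C2–C3. In the forward sense a chiral Lewis acid joins the ring B 1-vinylcyclohexene A1 and methacrolein A2 to give aldehyde A3.
- Merits: the road is convergent. C4 arrives with methyl and a carbonyl already differentiated, and the C1=C10 alkene is formed in place. After its key step this road is clearly shorter than the chosen one, which spends about eight steps on the alkene and on C4.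
- Weak points: the two alkyl substituents of A1 direct the dienophile in opposite regiochemical senses. The faces of A1 differ only by methyl against allyl on C9, so C5 is poorly controlled relative to C9. The catalyst must act on a chiral, hindered diene. A1 still contains the C8/C9 pair, so the hardest part of the molecule is only moved upstream.
- Comparison: the chosen plan fixes C8, C9 and C5 in one intramolecular event from achiral open-chain material, with alkene geometry deciding the relative configuration.

**Alternative 2:** The C9–C20 and C10–C20 bonds are traced to a cyclopropane. A zinc carbenoid, delivered by the C1 hydroxyl of the tetrasubstituted alkene A4, gives cyclopropane A5. Fragmentation of the three-membered ring then releases the C9 methyl.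
- Merits: hydroxyl-directed delivery on a rigid bicycle is about the most dependable way to set a methyl-bearing quaternary centre. C4 is carried with methyl and ester from the start. The C1 oxygen sits where the alkene must end. On certainty of C9, and on C4, this road is better than the chosen one.
- Weak points: A4 needs C1, C4, C5 and C8 in place on a decalin with a tetrasubstituted alkene, which means a long linear sequence. Such alkenes cyclopropanate slowly. Ring opening of A5 must break the C10–C20 bond and not the endocyclic C9–C10 bond.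
- Comparison: the chosen plan reaches a bicycle with four stereocentres in six steps from simple materials.

**Alternative 3:** Ring A is cut at C4–C5 only. Heating triene A6, whose (2Z,4Z)-dienoate arm hangs on the ring B cyclohexene, closes it by disrotatory 6π electrocyclisation to hexalin A7.
- Merits: the Z geometry at C3=C4 translates directly into methyl β and ester α at C4. The C1=C10 alkene is formed in place. Only the disubstituted C2=C3 alkene has to be hydrogenated afterwards. The road needs no ester differentiation and no deoxygenation, and here it beats the chosen plan.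
- Weak points: the ester must rotate inward, which retards closure. The trisubstituted (Z)-enoate isomerises at the temperatures needed. The sense of disrotation, which sets C5 against C8 and C9, is controlled only by the remote quaternary centre. 1,5-Hydrogen shifts in the cyclohexadiene can follow.
- Comparison: the chosen plan has its C5/C8/C9 relationship fixed by geometry and not by a small remote bias.

Key step: step 6

Assumption: the (S)-configured oxazaborolidinium is taken to give the enantiomer of 13 drawn, on the usual model in which the enone α-hydrogen contacts the ring oxygen and an aryl group screens one face; if the sense is the reverse, the (R)-catalyst is used and nothing else changes.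

## Route

Step 1
Reactants: 1 but-3-yn-1-ol
Product: 2 tert-butyl(but-3-yn-1-yloxy)dimethylsilane
Conditions: TBSCl, imidazole, CH2Cl2, 0 °C to rt
Reagents that add atoms: tert-butyldimethylsilyl chloride, CC(C)(C)[Si](C)(C)Cl
Why: Standard silylation of a primary alcohol; the ether keeps the oxygen from binding Me3Al and the later Lewis acid.

Step 2
Reactants: 2 tert-butyl(but-3-yn-1-yloxy)dimethylsilane; 3 acrolein
Product: 6 (E)-7-(tert-butyldimethylsilyloxy)-5-methylhepta-1,4-dien-3-ol (racemic), via alkenyldimethylalane 4 (not isolated), via lithium alkenylalanate 5 (not isolated)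
Conditions: Me3Al (2 equiv), Cp2ZrCl2 (0.2 equiv), CH2Cl2, 0 °C to rt; volatiles removed; n-BuLi (1 equiv), THF, −78 °C; 3, −78 to −20 °C
Reagents that add atoms: trimethylaluminium, C[Al](C)C
Why: Zirconium-catalysed carboalumination adds methyl and aluminium syn across the terminal alkyne with methyl on the internal carbon, which fixes the (E)-trisubstituted geometry. The derived ate complex adds 1,2 to the enal.

Step 3
Reactants: 6 (E)-7-(tert-butyldimethylsilyloxy)-5-methylhepta-1,4-dien-3-ol
Product: 7 (E)-7-(tert-butyldimethylsilyloxy)-5-methylhepta-1,4-dien-3-one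
Conditions: MnO2 (15 equiv), CH2Cl2, rt
Reagents that add atoms: none
Why: Activated MnO2 oxidises bis-allylic alcohols under neutral conditions that spare the silyl ether and the polymerisable vinyl ketone; 7 is used at once.

Step 4
Reactants: 8 dimethyl malonate; 9 (E)-pent-2-enal
Product: 10 dimethyl 2-[(E)-pent-2-en-1-ylidene]malonate
Conditions: TiCl4 (2 equiv), pyridine (4 equiv), THF, 0 °C to rt
Reagents that add atoms: none
Why: Titanium-mediated Knoevenagel condensation joins malonates and enals without competing conjugate addition; the (E)-alkene of 9 is untouched.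

Step 5
Reactants: 10 dimethyl 2-[(E)-pent-2-en-1-ylidene]malonate; 7 (E)-7-(tert-butyldimethylsilyloxy)-5-methylhepta-1,4-dien-3-one
Product: 12 dimethyl 2-[(1E,3E)-penta-1,3-dien-1-yl]-2-[(E)-7-(tert-butyldimethylsilyloxy)-5-methyl-3-oxohept-4-en-1-yl]malonate, via lithium trienolate 11 (not isolated)
Conditions: LiN(SiMe3)2 (1.05 equiv), THF, −78 °C; 7 (0.95 equiv), −78 °C; AcOH
Reagents that add atoms: none
Why: Deconjugative Michael addition. The doubly vinylogous malonate is deprotonated at its allylic CH2, and under kinetic control the trienolate reacts at the α-carbon with the unsubstituted vinyl terminus of 7, the β,β-disubstituted terminus being inert. α-Attack leaves the (1E,3E)-diene that the extended anion prefers.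

Step 6
Reactants: 12 dimethyl 2-[(1E,3E)-penta-1,3-dien-1-yl]-2-[(E)-7-(tert-butyldimethylsilyloxy)-5-methyl-3-oxohept-4-en-1-yl]malonate
Product: 13 dimethyl 9α-[2-(tert-butyldimethylsilyloxy)ethyl]-8β,9β-dimethyl-1-oxo-5αH,10αH-octal-6-ene-4,4-dicarboxylate (cis-fused cycloadduct)
Conditions: (S)-tetrahydro-1-(2-methylphenyl)-3,3-diphenyl-1H,3H-pyrrolo[1,2-c][1,3,2]oxazaborole (C24H24BNO, 0.2 equiv), HN(SO2CF3)2 (0.2 equiv), CH2Cl2, −40 to 0 °C
Reagents that add atoms: none
Why: The protonated oxazaborolidine binds the C1 carbonyl of the s-cis enone and lowers its LUMO, and the tethered (E,E)-diene adds in a concerted, asynchronous [4+2] in which C8–C9 bonding runs ahead of C5–C10; the closest known reaction types are the Lewis-acid-catalysed type 1 intramolecular Diels–Alder of 1,7,9-decatrien-3-ones and the oxazaborolidinium-catalysed Diels–Alder of acyclic enones. Ring B closes as the cyclohexene of the cycloaddition itself, and ring A closes in the same event as the six-membered carbocycle spanned by the four-atom tether C1–C4 between C10 and C5, cis-fused. C5 and C8 are related by suprafacial use of the (E,E)-diene (H-5 and H-8 cis), and C9 and C10 by the (E)-enone geometry (C1 and C20 cis). The two pairs are tied together by the endo position of the Lewis-acid-bound tether carbonyl, which puts the small C20 methyl and not the silyloxyethyl arm under the diene and so makes the C8 and C9 methyls cis. The absolute configuration is set by the catalyst alone, because the malonate carbon is not stereogenic and an aryl group of the catalyst screens one face of the bound enone. The step needs endo over exo selectivity (exo would give the C9 epimer) and face selectivity; the first rests on enone geometry and complexation, the second on the catalyst. The geminal esters speed closure by the Thorpe–Ingold effect, and a (1E,3Z)-diene impurity cannot reach the transition state. C10 is set here but is sacrificial.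

Step 7
Reactants: 13 cis-fused cycloadduct
Product: 15 dimethyl 9α-[2-(tert-butyldimethylsilyloxy)ethyl]-8β,9β-dimethyl-1-oxo-5αH,10βH-decalin-4,4-dicarboxylate (trans-fused), via cis-fused dihydro ketone 14 (not isolated)
Conditions: H2 (1 atm), Pd/C, EtOAc, rt; filtration; NaOMe (0.3 equiv), MeOH, rt
Reagents that add atoms: none
Why: Heterogeneous hydrogenation saturates the only C=C. Methoxide then equilibrates C10 through the C1 enolate to the trans-fused decalone, expected to be favoured because either chair form of the cis isomer has a syn-diaxial clash (C1 with the axial C8 methyl, or C4 with the C9 methyl). The trans fusion is wanted only to give H-10 an axial, anti-periplanar position for step 9.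

Step 8
Reactants: 15 trans-fused ketone
Product: 16 dimethyl 9α-[2-(tert-butyldimethylsilyloxy)ethyl]-1α-hydroxy-8β,9β-dimethyl-5αH,10βH-decalin-4,4-dicarboxylate (axial alcohol)
Conditions: LiBH(s-Bu)3 (1.5 equiv), THF, −78 °C; H2O
Reagents that add atoms: none
Why: Sterically controlled ketone reduction. The bulky borohydride attacks from the equatorial β direction, away from the axial C9 side chain that blocks the α face, and gives the axial 1α-alcohol, as with 11-oxo steroids. The esters are inert at −78 °C.

Step 9
Reactants: 16 axial alcohol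
Product: 18 dimethyl 9α-[2-(tert-butyldimethylsilyloxy)ethyl]-8β,9β-dimethyl-5αH-octal-1(10)-ene-4,4-dicarboxylate, via axial dichlorophosphate 17 (not isolated)
Conditions: POCl3 (5 equiv), pyridine, 0 to 70 °C
Reagents that add atoms: none
Why: Anti-periplanar E2 dehydration. H-10β and H-2β are both anti to the axial leaving group; loss of the tertiary ring-fusion hydrogen gives the trisubstituted alkene and relieves the syn-diaxial strain with C11, the regiochemistry known from axial 11β- and 6β-hydroxy steroids. No A(1,3) strain arises because C1 ends with hydrogen.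

Step 10
Reactants: 18 alkene diester
Product: 19 9α-[2-(tert-butyldimethylsilyloxy)ethyl]-4β-(methoxycarbonyl)-8β,9β-dimethyl-5αH-octal-1(10)-ene-4α-carboxylic acid
Conditions: LiOH·H2O (3 equiv), THF/MeOH/H2O, 50 °C; AcOH to pH 4–5
Reagents that add atoms: lithium hydroxide, [Li+].[OH-]
Why: Half-saponification of a geminal diester. The α-ester, trans to C6 on the neighbouring C5 and pseudo-equatorial, is the more exposed and should be hydrolysed first, as in 2-substituted cycloalkane-1,1-dicarboxylates; the carboxylate formed then protects the second ester. This step sets C4.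

Step 11
Reactants: 19 half-ester acid
Product: 20 9α-[2-(tert-butyldimethylsilyloxy)ethyl]-4β-(hydroxymethyl)-8β,9β-dimethyl-5αH-octal-1(10)-ene-4α-carboxylic acid
Conditions: LiEt3BH (4 equiv), THF, 0 °C to rt; AcOH/H2O
Reagents that add atoms: none
Why: Chemoselective hydride reduction: triethylborohydride reduces hindered esters quickly but leaves lithium carboxylates, alkenes and silyl ethers alone, so only C18 is reduced.

Step 12
Reactants: 20 hydroxy acid
Product: 22 methyl 9α-[2-(tert-butyldimethylsilyloxy)ethyl]-8β,9β-dimethyl-4β-{[(methylsulfanyl)carbonothioyl]oxymethyl}-5αH-octal-1(10)-ene-4α-carboxylate, via disodium xanthate carboxylate 21 (not isolated)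
Conditions: NaH (3 equiv), THF/DMF, 0 °C; CS2; MeI (excess), rt
Reagents that add atoms: carbon disulfide, S=C=S; iodomethane, CI
Why: Xanthate formation with concurrent carboxylate O-methylation. The alkoxide is trapped by CS2 before MeI is added, so no free alkoxide coexists with the ester and retro-aldol loss of formaldehyde is avoided.

Step 13
Reactants: 22 xanthate ester
Product: 23 methyl 9α-[2-(tert-butyldimethylsilyloxy)ethyl]-4β,8β,9β-trimethyl-5αH-octal-1(10)-ene-4α-carboxylate
Conditions: Bu3SnH (2.5 equiv), AIBN (0.2 equiv), toluene, 110 °C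
Reagents that add atoms: none
Why: Barton–McCombie deoxygenation. The primary neopentyl radical has no cyclisation path (attack on C10 or C1 would be 4-exo or 5-endo) and should be quenched by the stannane faster than a 1,2-ester shift. C18 becomes the 4β-methyl.

Step 14
Reactants: 23 silyl ether ester
Product: 24 methyl 9α-(2-hydroxyethyl)-4β,8β,9β-trimethyl-5αH-octal-1(10)-ene-4α-carboxylate
Conditions: TBAF (1.5 equiv), THF, rt
Reagents that add atoms: none
Why: Fluoride cleavage of a primary silyl ether; the hindered ester and the alkene are inert.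

Step 15
Reactants: 24 primary alcohol
Product: 25 methyl 9α-(2-iodoethyl)-4β,8β,9β-trimethyl-5αH-octal-1(10)-ene-4α-carboxylate
Conditions: I2, PPh3, imidazole, CH2Cl2, 0 °C to rt
Reagents that add atoms: iodine, II
Why: Appel-type iodination of a primary alcohol under buffered conditions that do not protonate the C1=C10 alkene.

Step 16
Reactants: 26 but-2-yn-1-ol
Product: 27 triethyl(but-2-yn-1-yloxy)silane
Conditions: Et3SiCl, imidazole, CH2Cl2, 0 °C
Reagents that add atoms: chlorotriethylsilane, CC[Si](CC)(CC)Cl
Why: Silylation of a primary alcohol; the triethylsilyl group is chosen so that it falls off in the mildly acidic work-up of step 19.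

Step 17
Reactants: 27 triethyl(but-2-yn-1-yloxy)silane
Product: 29 (E)-triethyl[(3-iodobut-2-en-1-yl)oxy]silane, via alkenylzirconocene chloride 28 (not isolated)
Conditions: Cp2Zr(H)Cl (2.2 equiv), THF, 50 °C; I2, 0 °C
Reagents that add atoms: iodine, II
Why: Hydrozirconation then iodinolysis. With excess hydride at 50 °C the syn adducts equilibrate to the one with zirconium on the less hindered, methyl-bearing carbon, and iodine replaces the metal with retention, so iodine ends trans to the CH2O group.

Step 18
Reactants: 25 primary iodide; 29 (E)-triethyl[(3-iodobut-2-en-1-yl)oxy]silane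
Product: 31 methyl 9α-[(E)-3-methyl-5-(triethylsilyloxy)pent-3-en-1-yl]-4β,8β,9β-trimethyl-5αH-octal-1(10)-ene-4α-carboxylate, via alkylzinc iodide 30 (not isolated)
Conditions: Zn dust (3 equiv, activated with BrCH2CH2Br and Me3SiCl), DMA, 40 °C; 29 (1.2 equiv), PdCl2(dppf) (0.05 equiv), THF, 45 °C
Reagents that add atoms: none
Why: Negishi sp3–sp2 coupling. Zinc inserts into the primary C–I bond without touching the ester, the alkenyl iodide couples with retention of the (E)-geometry, and the bidentate phosphine suppresses β-hydride elimination.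

Step 19
Reactants: 31 coupled methyl ester
Product: 33 9α-[(E)-5-hydroxy-3-methylpent-3-en-1-yl]-4β,8β,9β-trimethyl-5αH-octal-1(10)-ene-4α-carboxylic acid, via lithium carboxylate 32 (not isolated)
Conditions: n-PrSLi (from n-PrSH and n-BuLi, 5 equiv), HMPA, rt; AcOH/THF/H2O, rt
Reagents that add atoms: none
Why: Thiolate SN2 demethylation cleaves the ester at the O–CH3 bond, so the shielded acyl carbon need not be attacked; the triethylsilyl ether is hydrolysed in the acetic acid work-up that also frees the acid.

Step 20
Reactants: 33 hydroxy acid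
Product: 35 9α-[(E)-3-methyl-5-(propanoyloxy)pent-3-en-1-yl]-4β,8β,9β-trimethyl-5αH-octal-1(10)-ene-4α-carboxylic acid (4S,5S,8R,9S), via mixed anhydride 34 (not isolated)
Conditions: (EtCO)2O (3 equiv), pyridine, DMAP (0.1 equiv), CH2Cl2, 0 °C to rt; aq. NaHCO3/THF, rt; acidify to pH 4
Reagents that add atoms: propanoic anhydride, CCC(=O)OC(=O)CC
Why: DMAP-catalysed acylation of the primary allylic alcohol. The hindered carboxyl can only form a mixed anhydride, which bicarbonate hydrolyses at the unhindered propanoyl carbonyl and so returns the free acid.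

## Compound list

1 | but-3-yn-1-ol | C#CCCO | starting material
2 | tert-butyl(but-3-yn-1-yloxy)dimethylsilane | C#CCCO[Si](C)(C)C(C)(C)C | intermediate
3 | acrolein | C=CC=O | starting material
4 | [(E)-4-(tert-butyldimethylsilyloxy)-2-methylbut-1-en-1-yl]dimethylalane | C[Al](C)/C=C(\C)CCO[Si](C)(C)C(C)(C)C | intermediate
5 | lithium butyl[(E)-4-(tert-butyldimethylsilyloxy)-2-methylbut-1-en-1-yl]dimethylalanate | [Li+].CCCC[Al-](C)(C)/C=C(\C)CCO[Si](C)(C)C(C)(C)C | intermediate
6 | (E)-7-(tert-butyldimethylsilyloxy)-5-methylhepta-1,4-dien-3-ol (racemic) | C=CC(O)/C=C(\C)CCO[Si](C)(C)C(C)(C)C | intermediate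
7 | (E)-7-(tert-butyldimethylsilyloxy)-5-methylhepta-1,4-dien-3-one | C=CC(=O)/C=C(\C)CCO[Si](C)(C)C(C)(C)C | intermediate
8 | dimethyl malonate | COC(=O)CC(=O)OC | starting material
9 | (E)-pent-2-enal | CC/C=C/C=O | starting material
10 | dimethyl 2-[(E)-pent-2-en-1-ylidene]malonate | CC/C=C/C=C(C(=O)OC)C(=O)OC | intermediate
11 | lithium trienolate of 10 | [Li+].COC(=O)C(/C=C/C=C/C)=C([O-])OC | intermediate
12 | dimethyl 2-[(1E,3E)-penta-1,3-dien-1-yl]-2-[(E)-7-(tert-butyldimethylsilyloxy)-5-methyl-3-oxohept-4-en-1-yl]malonate | C/C=C/C=C/C(C(=O)OC)(C(=O)OC)CCC(=O)/C=C(\C)CCO[Si](C)(C)C(C)(C)C | intermediate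
13 | dimethyl 9α-[2-(tert-butyldimethylsilyloxy)ethyl]-8β,9β-dimethyl-1-oxo-5αH,10αH-octal-6-ene-4,4-dicarboxylate | CC(C)(C)[Si](C)(C)OCC[C@]1(C)[C@H]2C(=O)CCC(C(=O)OC)(C(=O)OC)[C@H]2C=C[C@H]1C | intermediate
14 | 6,7-dihydro derivative of 13 (cis-fused, 5αH,10αH) | CC(C)(C)[Si](C)(C)OCC[C@]1(C)[C@H]2C(=O)CCC(C(=O)OC)(C(=O)OC)[C@H]2CC[C@H]1C | intermediate
15 | dimethyl 9α-[2-(tert-butyldimethylsilyloxy)ethyl]-8β,9β-dimethyl-1-oxo-5αH,10βH-decalin-4,4-dicarboxylate | CC(C)(C)[Si](C)(C)OCC[C@]1(C)[C@@H]2C(=O)CCC(C(=O)OC)(C(=O)OC)[C@H]2CC[C@H]1C | intermediate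
16 | dimethyl 9α-[2-(tert-butyldimethylsilyloxy)ethyl]-1α-hydroxy-8β,9β-dimethyl-5αH,10βH-decalin-4,4-dicarboxylate | CC(C)(C)[Si](C)(C)OCC[C@]1(C)[C@@H]2[C@H](O)CCC(C(=O)OC)(C(=O)OC)[C@H]2CC[C@H]1C | intermediate
17 | 1α-dichlorophosphate of 16 | CC(C)(C)[Si](C)(C)OCC[C@]1(C)[C@@H]2[C@H](OP(=O)(Cl)Cl)CCC(C(=O)OC)(C(=O)OC)[C@H]2CC[C@H]1C | intermediate
18 | dimethyl 9α-[2-(tert-butyldimethylsilyloxy)ethyl]-8β,9β-dimethyl-5αH-octal-1(10)-ene-4,4-dicarboxylate | CC(C)(C)[Si](C)(C)OCC[C@]1(C)C2=CCCC(C(=O)OC)(C(=O)OC)[C@H]2CC[C@H]1C | intermediate
19 | 9α-[2-(tert-butyldimethylsilyloxy)ethyl]-4β-(methoxycarbonyl)-8β,9β-dimethyl-5αH-octal-1(10)-ene-4α-carboxylic acid | CC(C)(C)[Si](C)(C)OCC[C@]1(C)C2=CCC[C@](C(=O)OC)(C(=O)O)[C@H]2CC[C@H]1C | intermediate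
20 | 9α-[2-(tert-butyldimethylsilyloxy)ethyl]-4β-(hydroxymethyl)-8β,9β-dimethyl-5αH-octal-1(10)-ene-4α-carboxylic acid | CC(C)(C)[Si](C)(C)OCC[C@]1(C)C2=CCC[C@](CO)(C(=O)O)[C@H]2CC[C@H]1C | intermediate
21 | disodium salt of 20 O-dithiocarbonate (xanthate carboxylate) | [Na+].[Na+].CC(C)(C)[Si](C)(C)OCC[C@]1(C)C2=CCC[C@](COC(=S)[S-])(C(=O)[O-])[C@H]2CC[C@H]1C | intermediate
22 | methyl 9α-[2-(tert-butyldimethylsilyloxy)ethyl]-8β,9β-dimethyl-4β-{[(methylsulfanyl)carbonothioyl]oxymethyl}-5αH-octal-1(10)-ene-4α-carboxylate | CC(C)(C)[Si](C)(C)OCC[C@]1(C)C2=CCC[C@](COC(=S)SC)(C(=O)OC)[C@H]2CC[C@H]1C | intermediate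
23 | methyl 9α-[2-(tert-butyldimethylsilyloxy)ethyl]-4β,8β,9β-trimethyl-5αH-octal-1(10)-ene-4α-carboxylate | CC(C)(C)[Si](C)(C)OCC[C@]1(C)C2=CCC[C@](C)(C(=O)OC)[C@H]2CC[C@H]1C | intermediate
24 | methyl 9α-(2-hydroxyethyl)-4β,8β,9β-trimethyl-5αH-octal-1(10)-ene-4α-carboxylate | OCC[C@]1(C)C2=CCC[C@](C)(C(=O)OC)[C@H]2CC[C@H]1C | intermediate
25 | methyl 9α-(2-iodoethyl)-4β,8β,9β-trimethyl-5αH-octal-1(10)-ene-4α-carboxylate | ICC[C@]1(C)C2=CCC[C@](C)(C(=O)OC)[C@H]2CC[C@H]1C | intermediate
26 | but-2-yn-1-ol | CC#CCO | starting material
27 | triethyl(but-2-yn-1-yloxy)silane | CC#CCO[Si](CC)(CC)CC | intermediate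
28 | chloro[(E)-4-(triethylsilyloxy)but-2-en-2-yl]zirconocene | CC[Si](CC)(CC)OC/C=C(\C)[Zr](Cl)(C1C=CC=C1)C1C=CC=C1 | intermediate
29 | (E)-triethyl[(3-iodobut-2-en-1-yl)oxy]silane | CC[Si](CC)(CC)OC/C=C(\C)I | intermediate
30 | alkylzinc iodide from 25 | I[Zn]CC[C@]1(C)C2=CCC[C@](C)(C(=O)OC)[C@H]2CC[C@H]1C | intermediate
31 | methyl 9α-[(E)-3-methyl-5-(triethylsilyloxy)pent-3-en-1-yl]-4β,8β,9β-trimethyl-5αH-octal-1(10)-ene-4α-carboxylate | CC[Si](CC)(CC)OC/C=C(\C)CC[C@]1(C)C2=CCC[C@](C)(C(=O)OC)[C@H]2CC[C@H]1C | intermediate
32 | lithium 9α-[(E)-3-methyl-5-(triethylsilyloxy)pent-3-en-1-yl]-4β,8β,9β-trimethyl-5αH-octal-1(10)-ene-4α-carboxylate | [Li+].CC[Si](CC)(CC)OC/C=C(\C)CC[C@]1(C)C2=CCC[C@](C)(C(=O)[O-])[C@H]2CC[C@H]1C | intermediate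
33 | 9α-[(E)-5-hydroxy-3-methylpent-3-en-1-yl]-4β,8β,9β-trimethyl-5αH-octal-1(10)-ene-4α-carboxylic acid | OC/C=C(\C)CC[C@]1(C)C2=CCC[C@](C)(C(=O)O)[C@H]2CC[C@H]1C | intermediate
34 | mixed propanoic anhydride of 35 at C19 | CCC(=O)OC/C=C(\C)CC[C@]1(C)C2=CCC[C@](C)(C(=O)OC(=O)CC)[C@H]2CC[C@H]1C | intermediate
35 | 9α-[(E)-3-methyl-5-(propanoyloxy)pent-3-en-1-yl]-4β,8β,9β-trimethyl-5αH-octal-1(10)-ene-4α-carboxylic acid, (4S,5S,8R,9S) | CCC(=O)OC/C=C(\C)CC[C@]1(C)C2=CCC[C@](C)(C(=O)O)[C@H]2CC[C@H]1C | target

## Step count and risks

Total step count: 20. Longest linear sequence: 17 steps (steps 1–3, 5–15 and 18–20, from but-3-yn-1-ol).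

**Step 6 (key step).** The likeliest failure is lack of turnover or poor face selectivity. The β,β-disubstituted enone is a slow, hindered dienophile, and the two ester carbonyls compete with the ketone for the boron cation; prolonged exposure may also cost the silyl ether. The fallback sets out from 12 and returns at 13. 12 is cyclised with the achiral Lewis acid Me2AlCl (CH2Cl2, −78 to 0 °C), the classical promoter for such trienones, to the racemic cis-fused cycloadduct F1. The enantiomers are then separated by preparative chromatography on a polysaccharide chiral stationary phase; the wanted one is 13.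

**Step 5.** The ambident trienolate may react at its remote terminus instead of the α-carbon, or the vinyl ketone may oligomerise under the basic conditions. The fallback sets out from 10 and returns at 12. The trienolate of 10 (NaH, DMF) is alkylated irreversibly at the α-carbon with 2-(2-bromoethyl)-1,3-dioxolane to give acetal F2. Aqueous acetic acid frees aldehyde F3. A Nozaki–Hiyama–Kishi coupling (CrCl2, catalytic NiCl2, DMSO) with vinyl iodide F4, obtained from 2 by the carboalumination of step 2 followed by iodinolysis, gives allylic alcohol F5. MnO2 oxidation gives 12.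

**Step 9.** Elimination may run toward C2, or phosphorylation of the hindered axial hydroxyl may be too slow. The fallback sets out from 15 and returns at 18, and makes the regiochemistry structural. Kinetic enolisation of 15 toward C2 (LDA, Me3SiCl) gives silyl enol ether F6. Saegusa oxidation with Pd(OAc)2 gives the C2=C3 enone F7, whose only remaining enolisable hydrogen is H-10. KN(SiMe3)2 and N-phenyltriflimide give dienyl triflate F8. Formate reduction (Pd(OAc)2, PPh3, Bu3N, HCO2H) gives the 1(10),2-diene F9. Diimide, generated from 2-nitrobenzenesulfonohydrazide, reduces the disubstituted C2=C3 bond only and gives 18.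

**Step 10.** Hydrolysis may discriminate poorly between the two diastereotopic esters, which would carry the C4 epimer forward. The fallback sets out from 18 and returns at 22, and lets the alkene choose the ester. Iodine in acetonitrile closes the pseudo-axial 4β-ester onto C10 from the β face, with loss of iodomethane, to give iodolactone ester F10. Zinc in acetic acid reopens it to the alkene acid F11, which has the free carboxyl at C18 and the ester at C19. BH3·THF at 0 °C reduces only the acid, to hydroxy ester F12. Xanthate formation (NaH, CS2, MeI) gives 22.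

**Step 13.** Fragmentation of the stannyl radical adduct to a primary neopentyl radical may be too slow, so that alcohol is returned or a 1,2-ester shift intervenes. The fallback sets out from 20 and returns at 23. Trimethylsilyldiazomethane converts 20 into hydroxy ester F12. The periodinane DMP oxidises it to aldehyde F13. 4-Methylbenzenesulfonohydrazide gives tosylhydrazone F14. Catecholborane followed by sodium acetate reduces the hydrazone carbon to the methyl group of 23.

## Further compounds

F1 | step 6 | racemic dimethyl 9-[2-(tert-butyldimethylsilyloxy)ethyl]-8,9-dimethyl-1-oxo-octal-6-ene-4,4-dicarboxylate (racemate of 13; one enantiomer drawn) | CC(C)(C)[Si](C)(C)OCC[C@]1(C)[C@H]2C(=O)CCC(C(=O)OC)(C(=O)OC)[C@H]2C=C[C@H]1C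
F2 | step 5 | dimethyl 2-[2-(1,3-dioxolan-2-yl)ethyl]-2-[(1E,3E)-penta-1,3-dien-1-yl]malonate | C/C=C/C=C/C(C(=O)OC)(C(=O)OC)CCC1OCCO1
F3 | step 5 | dimethyl 2-(3-oxopropyl)-2-[(1E,3E)-penta-1,3-dien-1-yl]malonate | C/C=C/C=C/C(C(=O)OC)(C(=O)OC)CCC=O
F4 | step 5 | (E)-tert-butyl[(4-iodo-3-methylbut-3-en-1-yl)oxy]dimethylsilane | I/C=C(\C)CCO[Si](C)(C)C(C)(C)C
F5 | step 5 | dimethyl 2-[(E)-7-(tert-butyldimethylsilyloxy)-3-hydroxy-5-methylhept-4-en-1-yl]-2-[(1E,3E)-penta-1,3-dien-1-yl]malonate | C/C=C/C=C/C(C(=O)OC)(C(=O)OC)CCC(O)/C=C(\C)CCO[Si](C)(C)C(C)(C)C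
F6 | step 9 | 1-(trimethylsilyloxy)-1(2)-ene from 15 (trans-fused) | CC(C)(C)[Si](C)(C)OCC[C@]1(C)[C@@H]2C(O[Si](C)(C)C)=CCC(C(=O)OC)(C(=O)OC)[C@H]2CC[C@H]1C
F7 | step 9 | trans-fused 2-en-1-one diester | CC(C)(C)[Si](C)(C)OCC[C@]1(C)[C@@H]2C(=O)C=CC(C(=O)OC)(C(=O)OC)[C@H]2CC[C@H]1C
F8 | step 9 | 1-(trifluoromethylsulfonyloxy)-1(10),2-diene diester | CC(C)(C)[Si](C)(C)OCC[C@]1(C)C2=C(OS(=O)(=O)C(F)(F)F)C=CC(C(=O)OC)(C(=O)OC)[C@H]2CC[C@H]1C
F9 | step 9 | 1(10),2-diene diester | CC(C)(C)[Si](C)(C)OCC[C@]1(C)C2=CC=CC(C(=O)OC)(C(=O)OC)[C@H]2CC[C@H]1C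
F10 | step 10 | 1α-iodo 18,10β-lactone methyl 19-ester | CC(C)(C)[Si](C)(C)OCC[C@]1(C)[C@@]2(OC(=O)[C@]3(C(=O)OC)CC[C@H]2I)[C@@H]3CC[C@H]1C
F11 | step 10 | 9α-[2-(tert-butyldimethylsilyloxy)ethyl]-4α-(methoxycarbonyl)-8β,9β-dimethyl-5αH-octal-1(10)-ene-4β-carboxylic acid | CC(C)(C)[Si](C)(C)OCC[C@]1(C)C2=CCC[C@](C(=O)O)(C(=O)OC)[C@H]2CC[C@H]1C
F12 | step 10 | methyl 9α-[2-(tert-butyldimethylsilyloxy)ethyl]-4β-(hydroxymethyl)-8β,9β-dimethyl-5αH-octal-1(10)-ene-4α-carboxylate | CC(C)(C)[Si](C)(C)OCC[C@]1(C)C2=CCC[C@](CO)(C(=O)OC)[C@H]2CC[C@H]1C
F13 | step 13 | methyl 9α-[2-(tert-butyldimethylsilyloxy)ethyl]-4β-formyl-8β,9β-dimethyl-5αH-octal-1(10)-ene-4α-carboxylate | CC(C)(C)[Si](C)(C)OCC[C@]1(C)C2=CCC[C@](C=O)(C(=O)OC)[C@H]2CC[C@H]1C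
F14 | step 13 | 4-methylbenzenesulfonylhydrazone of F13 | CC(C)(C)[Si](C)(C)OCC[C@]1(C)C2=CCC[C@](C=NNS(=O)(=O)c3ccc(C)cc3)(C(=O)OC)[C@H]2CC[C@H]1C
A1 | alternative 1 | 6-allyl-5,6-dimethyl-1-vinylcyclohexene (ring B diene) | C=CC[C@]1(C)C(C=C)=CCC[C@H]1C
A2 | alternative 1 | methacrolein | C=C(C)C=O
A3 | alternative 1 | 9-allyl 1(10)-octalin C18 aldehyde | C=CC[C@]1(C)C2=CCC[C@](C)(C=O)[C@H]2CC[C@H]1C
A4 | alternative 2 | 9(10)-ene C1 alcohol with silyloxypropyl chain and C4 methyl ester | CC(C)(C)[Si](C)(C)OCCCC1=C2[C@@H](O)CC[C@](C)(C(=O)OC)[C@H]2CC[C@H]1C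
A5 | alternative 2 | 9,10-methano decalin C1 alcohol | CC(C)(C)[Si](C)(C)OCCC[C@]12C[C@]13[C@@H](O)CC[C@](C)(C(=O)OC)[C@H]3CC[C@H]2C
A6 | alternative 3 | ring B cyclohexene bearing the (2Z,4Z)-2-methylpenta-2,4-dienoate arm | CC(C)(C)[Si](C)(C)OCCC[C@]1(C)C(/C=C\C=C(/C(=O)OC)C)=CCC[C@H]1C
A7 | alternative 3 | 1(10),2-hexalin methyl ester | CC(C)(C)[Si](C)(C)OCCC[C@]1(C)C2=CC=C[C@](C)(C(=O)OC)[C@H]2CC[C@H]1C
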